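**Retrosynthetic overview**
1. Side chain last: the C3 carbinol by CBS reduction of an enone made by Wittig olefination of a C6 aldehyde; the C6 quaternary centre by formaldehyde aldol of that aldehyde, which comes from the bridging ketone.
2. Piperidine: both ring C–N bonds closed in one methylamine/formaldehyde aza-annulation across the two α-carbons of a tricyclic cycloheptenone.
3. Cycloheptenone from the corresponding cyclohexanone by one-carbon ring expansion.
4. Ring C (cyclopentane ester) by a new palladium-catalysed (3+2) annulation of an enantioenriched allyl carbonate–ketone with methyl propiolate, then face-selective hydrogenation.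
5. Ring order: B (6-methoxy-1-indanone; asymmetric transfer hydrogenation, Birch) → six-membered ketone → C → seven-membered ring → piperidine → side chain.

Assumptions and numbering: atoms are numbered C1–C5 (side chain, C3 = carbinol), C6 (quaternary, bears C7H2OH), C8 (methine), C9, C10, C11=C12, C13 (methine), C14, C15, C16 (bears CO2Me), C17, C18 (quaternary), C19 (CH2N), N20, C21 (CH2N); ester and N-methyl carbons are unnumbered. The acyl ylide of step 10 is taken as a catalogue reagent. The palladium annulation is taken to run with net retention at C13.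

Step 1
Reactants: 1 6-methoxy-1-indanone
Product: 2 (1R)-6-methoxy-2,3-dihydro-1H-inden-1-ol
Conditions: RuCl[(R,R)-TsDPEN](p-cymene) (0.5 mol %), HCO2H–Et3N (5:2), CH2Cl2, 30 °C
Reagents that add atoms: none
Why: Noyori–Ikariya asymmetric transfer hydrogenation of an aryl ketone, in which the (R,R)-TsDPEN ruthenium hydride reduces one face of the indanone and sets the future C13 as (R).

Step 2
Reactants: 2 (1R)-6-methoxy-2,3-dihydro-1H-inden-1-ol
Product: 4 (1R)-1-hydroxy-1,2,3,4,5,7-hexahydro-6H-inden-6-one, via dienol ether 3 (not isolated)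
Conditions: n-BuLi, THF, −78 °C; Li, NH3(l), t-BuOH, −78 to −33 °C; NH4Cl; then (CO2H)2 (cat.), MeOH–H2O, 0 °C to rt
Reagents that add atoms: water (O)
Why: Birch reduction of the anisole ring (the benzylic oxygen is kept as its lithium alkoxide to suppress hydrogenolysis) leaves the tetrasubstituted C11=C12 alkene, and mild enol ether hydrolysis gives the β,γ-unsaturated ketone without touching the carbinol centre.

Step 3
Reactants: 4 (1R)-1-hydroxy-1,2,3,4,5,7-hexahydro-6H-inden-6-one
Product: 5 tert-butyl (1R)-6-oxo-2,3,4,5,6,7-hexahydro-1H-inden-1-yl carbonate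
Conditions: Boc2O, DMAP (10 mol %), MeCN, 0 °C to rt
Reagents that add atoms: di-tert-butyl dicarbonate (CC(C)(C)OC(=O)OC(=O)OC(C)(C)C)
Why: DMAP-catalysed carbonate formation on the secondary allylic alcohol, with the stereocentre untouched.

Step 4
Reactants: 5 tert-butyl (1R)-6-oxo-2,3,4,5,6,7-hexahydro-1H-inden-1-yl carbonate; 6 methyl propiolate
Product: 7 tricyclic keto dienoate (13R,18R)
Conditions: Pd2(dba)3·CHCl3 (2.5 mol %), P(O-i-Pr)3 (15 mol %), toluene, 40 °C, slow addition of 6
Reagents that add atoms: none
Why: Proposed new method: zerovalent palladium ionises the allyl carbonate with inversion, the released tert-butoxide removes a C18 proton (alpha to the ketone, on the central allyl carbon) to give a ketone-stabilised palladium trimethylenemethane zwitterion, its enolate carbon C18 adds to the propiolate and the resulting allenoate closes on the allyl terminus C13 on the face away from palladium, so the (R)-carbinol configuration is passed to C13 with net retention and H18 ends cis to H13; the closest known reaction type is the Trost palladium trimethylenemethane (3+2) cycloaddition with acyl- or cyano-stabilised donors generated by proton transfer, not yet shown for a ring-embedded ketone donor or an alkynoate acceptor.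

Step 5
Reactants: 7 tricyclic keto dienoate (13R,18R)
Product: 8 tricyclic keto ester (13S,16S,18R)
Conditions: H2 (1 atm), 10% Pd/C, EtOAc, rt
Reagents that add atoms: none
Why: Heterogeneous hydrogenation of the trisubstituted enoate from the convex face that carries H13 and H18, which puts the ester on the concave face (C16 S) and leaves the tetrasubstituted C11=C12 alkene.

Step 6
Reactants: 8 tricyclic keto ester (13S,16S,18R)
Product: 10 ring-expanded keto ester (13S,16S,18R), via α-silyl ketone 9 (not isolated)
Conditions: TMSCHN2, Sc(OTf)3 (10 mol %), CH2Cl2, −78 to 0 °C; then 1 M HCl, THF, rt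
Reagents that add atoms: trimethylsilyldiazomethane (C[Si](C)(C)C=[N+]=[N-])
Why: Lewis acid-catalysed diazoalkane homologation (Tiffeneau–Demjanov-type ring expansion) in which the less substituted α-carbon C9 migrates, so the new carbon C8 is inserted between C6 and C9, and the α-silyl group is lost on acidic work-up; no stereocentre is involved.

Step 7
Reactants: 10 ring-expanded keto ester (13S,16S,18R)
Product: 11 bridged amino ketone (8S,13S,16S,18R)
Conditions: MeNH2 (33% in EtOH), (CH2O)n, AcOH, 80 °C
Reagents that add atoms: methylamine (CN); formaldehyde (C=O)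
Why: Double Mannich aza-annulation (Robinson–Schöpf type) in which methylamine forms the N–C19 and N–C21 bonds as iminium ions that are captured by the enols at C8 and C18; the bridge can only close cis, C19 enters C18 on the H13 face opposite the ester-bearing flap of ring C (the position of the former C18 hydrogen), and C8 follows from the bridged ring.

Step 8
Reactants: 11 bridged amino ketone (8S,13S,16S,18R)
Product: 12 methyl enol ether (8R,13S,16S,18S)
Conditions: Ph3P(CH2OMe)Cl, KN(SiMe3)2, THF, 0 to 50 °C
Reagents that add atoms: (methoxymethyl)triphenylphosphonium chloride (COC[P+](c1ccccc1)(c1ccccc1)c1ccccc1.[Cl-])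
Why: Wittig methoxymethylenation of the non-enolisable bridging ketone gives the enol ether as an inconsequential E/Z mixture.

Step 9
Reactants: 12 methyl enol ether (8R,13S,16S,18S)
Product: 14 hydroxymethyl aldehyde (6R,8R,13S,16S,18S), via aldehyde 13 (not isolated)
Conditions: 2 M HCl, THF, rt; then Et3N, 37% aq. CH2O, 40 °C
Reagents that add atoms: water (O); formaldehyde (C=O)
Why: Enol ether hydrolysis then amine-mediated crossed aldol with formaldehyde (Tollens-type hydroxymethylation), in which CH2O approaches C6 from the carbocyclic face (over sp2 C12, away from the axial C19 and C21 hydrogens of the piperidine), placing CH2OH syn to the cycloheptene and CHO syn to nitrogen.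

Step 10
Reactants: 14 hydroxymethyl aldehyde (6R,8R,13S,16S,18S); 15 1-(triphenylphosphoranylidene)butan-2-one
Product: 16 (4E)-enone (6S,8R,13S,16S,18S)
Conditions: toluene, 90 °C
Reagents that add atoms: none
Why: Wittig olefination with a stabilised acyl ylide gives the (E)-enone under neutral conditions, which avoids retro-aldol of the β-hydroxy aldehyde.

Step 11
Reactants: 16 (4E)-enone (6S,8R,13S,16S,18S)
Product: 17 (3S,4E)-allylic alcohol (3S,6S,8R,13S,16S,18S)
Conditions: (R)-2-methyl-CBS-oxazaborolidine (0.5 equiv), catecholborane, toluene, −78 °C; then MeOH, aq. NaHCO3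
Reagents that add atoms: none
Why: Corey–Bakshi–Shibata reduction, in which the (R)-oxazaborolidine treats the alkenyl group as the large substituent and sets C3 as (S) under reagent control, while the ester is inert to catecholborane at −78 °C.

Step 12
Reactants: 17 (3S,4E)-allylic alcohol (3S,6S,8R,13S,16S,18S)
Product: 18 target CNP0291564.1 (3S,6S,8R,13S,16S,18S)
Conditions: H2 (4 atm), RhCl(PPh3)3 (10 mol %), toluene–EtOH, 40 °C
Reagents that add atoms: none
Why: Homogeneous hydrogenation reduces only the disubstituted C4=C5 alkene and leaves the tetrasubstituted C11=C12 alkene, the ester and all stereocentres.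

**Compound list**
1 | 6-methoxy-1-indanone | O=C1CCc2ccc(OC)cc21 | starting material
2 | (1R)-6-methoxy-2,3-dihydro-1H-inden-1-ol | O[C@@H]1CCc2ccc(OC)cc21 | intermediate
3 | (1R)-6-methoxy-2,3,4,7-tetrahydro-1H-inden-1-ol (dienol ether) | COC1=CCC2=C(C1)[C@H](O)CC2 | intermediate
4 | (1R)-1-hydroxy-1,2,3,4,5,7-hexahydro-6H-inden-6-one (C13 R) | O=C1CCC2=C(C1)[C@H](O)CC2 | intermediate
5 | tert-butyl (1R)-6-oxo-2,3,4,5,6,7-hexahydro-1H-inden-1-yl carbonate | O=C1CCC2=C(C1)[C@H](OC(=O)OC(C)(C)C)CC2 | intermediate
6 | methyl propiolate | C#CC(=O)OC | starting material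
7 | tricyclic keto dienoate (13R,18R): cyclohexanone (C6=O) fused at C11=C12 to ring B and through C18/C13 to cyclopentene ring C (C16=C17, CO2Me on C16); H13 and H18 cis | O=C1CCC2=C3[C@H]1C=C(C(=O)OC)[C@@H]3CC2 | intermediate
8 | tricyclic keto ester (13S,16S,18R): as 7 with ring C saturated, CO2Me cis to C14 | O=C1CCC2=C3[C@H]1C[C@H](C(=O)OC)[C@@H]3CC2 | intermediate
9 | α-silyl ketone (13S,16S,18R; C8 epimers): cycloheptanone with SiMe3 on C8 | O=C1C([Si](C)(C)C)CCC2=C3[C@H]1C[C@H](C(=O)OC)[C@@H]3CC2 | intermediate
10 | ring-expanded keto ester (13S,16S,18R): cycloheptanone homologue of 8 | O=C1CCCC2=C3[C@H]1C[C@H](C(=O)OC)[C@@H]3CC2 | intermediate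
11 | bridged amino ketone (8S,13S,16S,18R): N-methylpiperidine bridging C18 and C8, C6 ketone as one-carbon bridge | O=C1[C@H]2CCC3=C4[C@@H](CC3)[C@@H](C(=O)OC)C[C@]41CN(C)C2 | intermediate
12 | methyl enol ether (8R,13S,16S,18S): C6=CH–OMe, E/Z mixture | COC=C1[C@H]2CCC3=C4[C@@H](CC3)[C@@H](C(=O)OC)C[C@]41CN(C)C2 | intermediate
13 | C6 aldehyde (8R,13S,16S,18R; C6 epimers) | O=CC1[C@H]2CCC3=C4[C@@H](CC3)[C@@H](C(=O)OC)C[C@]41CN(C)C2 | intermediate
14 | hydroxymethyl aldehyde (6R,8R,13S,16S,18S): C6 bears CHO (syn to N) and CH2OH (syn to cycloheptene) | O=C[C@]1(CO)[C@H]2CCC3=C4[C@@H](CC3)[C@@H](C(=O)OC)C[C@]41CN(C)C2 | intermediate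
15 | 1-(triphenylphosphoranylidene)butan-2-one | CCC(=O)C=P(c1ccccc1)(c1ccccc1)c1ccccc1 | starting material
16 | (4E)-enone (6S,8R,13S,16S,18S) | CCC(=O)/C=C/[C@]1(CO)[C@H]2CCC3=C4[C@@H](CC3)[C@@H](C(=O)OC)C[C@]41CN(C)C2 | intermediate
17 | (3S,4E)-allylic alcohol (3S,6S,8R,13S,16S,18S) | CC[C@H](O)/C=C/[C@]1(CO)[C@H]2CCC3=C4[C@@H](CC3)[C@@H](C(=O)OC)C[C@]41CN(C)C2 | intermediate
18 | CNP0291564.1 (3S,6S,8R,13S,16S,18S) | CC[C@H](O)CC[C@]1(CO)[C@H]2CCC3=C4[C@@H](CC3)[C@@H](C(=O)OC)C[C@]41CN(C)C2 | target

**Step count and risks**
Total step count: 12. Longest linear sequence: 12 steps (1 to 18).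

Step 4 (proposed annulation) is the most likely to fail. The allyl palladium species may lose a β-hydrogen, the enolate may O-allylate, or the allenoate may be protonated before ring closure. The fallback runs from 5 to 7 by known reactions. Cs2CO3-mediated conjugate addition of the C18 methylene of 5 to methyl propiolate gives the (E)-acrylate adduct F1. Dual PBu3/Pd(PPh3)4 catalysis then closes ring C by an intramolecular Morita–Baylis–Hillman-type allylic alkylation: the phosphine adds to C17, the ester enolate carbon C16 attacks the allyl palladium terminus C13, and the phosphine is expelled to give 7. If either mode turns out to invert C13, the (S,S)-TsDPEN catalyst in step 1 supplies the matching carbinol.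

Step 7 (double Mannich) may give poly-aminomethylation or vinylogous attack at C11. The fallback runs from 10 to 11. α-Methylenation at C8 ((CH2O)n, i-Pr2NH·CF3CO2H, THF, reflux) gives the exo-methylene ketone F2. Conjugate addition of MeNH2 forms the N–C21 bond and gives the amino ketone F3. One equivalent of CH2O in AcOH then closes the ring on C18 by an intramolecular Mannich reaction to give 11.

Step 9 (C6 quaternary centre) may fail if formaldehyde enters from the piperidine face or shows low selectivity. The fallback runs from 13 to 18 and uses that opposite facial preference. Michael addition of aldehyde 13 to ethyl vinyl ketone (cat. DBU, THF) puts the 3-oxopentyl chain on the piperidine face and leaves CHO as C7, giving the keto aldehyde F4. NaBH4 at −78 °C reduces only the aldehyde to the hydroxy ketone F5. An (S)-selective ketoreductase (NADP+, i-PrOH, pH 7 buffer) then reduces the ethyl ketone to 18.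

**Further compounds**
F1 | step 4 | (E)-acrylate Michael adduct of 5 at C18 (C13 R, C18 epimers) | O=C1CCC2=C([C@H](OC(=O)OC(C)(C)C)CC2)C1/C=C/C(=O)OC
F2 | step 7 | C8 exo-methylene ketone (13S,16S,18R) | O=C1C(=C)CCC2=C3[C@H]1C[C@H](C(=O)OC)[C@@H]3CC2
F3 | step 7 | C8 (methylaminomethyl) ketone (13S,16S,18R; C8 epimers) | O=C1C(CNC)CCC2=C3[C@H]1C[C@H](C(=O)OC)[C@@H]3CC2
F4 | step 9 | keto aldehyde: C6 bears 3-oxopentyl (syn to N) and CHO (syn to cycloheptene) | CCC(=O)CC[C@]1(C=O)[C@H]2CCC3=C4[C@@H](CC3)[C@@H](C(=O)OC)C[C@]41CN(C)C2
F5 | step 9 | hydroxy ketone: 3-oxo analogue of the target | CCC(=O)CC[C@]1(CO)[C@H]2CCC3=C4[C@@H](CC3)[C@@H](C(=O)OC)C[C@]41CN(C)C2
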